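## Retrosynthetic overview

1. The target comes from methyl (2R,3R)-3-acetoxy-2-methyl-2-(4-methylpent-3-en-1-yl)chromane-6-carboxylate by a last-step electrochemical, (PhSe)2-catalysed allylic hydroxylation with double-bond transposition.
2. The pyran ring (the only ring made; the benzene ring is bought) and the C-3 acetate come together from an open-chain phenol 1,2-diol: the diol is turned into an acetoxonium ion and the phenol oxygen opens it at the tertiary carbon with inversion.
3. The tertiary carbinol comes from chelation-controlled MeMgBr addition to an (R)-alpha-hydroxy ketone, made from a Weinreb amide and the homoprenyl Grignard reagent.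
4. The ArCH2 bond (C-4 to C-4a) comes from a photochemical NiCl2·glyme/Ir[dF(CF3)ppy]2(dtbbpy)PF6 decarboxylative coupling of the acetonide acid of (R)-malic acid with methyl 4-acetoxy-3-bromobenzoate.
5. Stereochemistry: C-3 is bought with (R)-malic acid; C-2 is set by it through the chelate and then inverted stereospecifically in the ring closure.

Assumption: the acetonide acid of (R)-malic acid is bought as a catalogue compound (it is also one step from (R)-malic acid and 2,2-dimethoxypropane).

## Route

Step 1
Reactants: 1 methyl 3-bromo-4-hydroxybenzoate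
Product: 2 methyl 4-acetoxy-3-bromobenzoate
Conditions: Ac2O, pyridine, DMAP (cat.), CH2Cl2, 0 °C to rt
Reagents that add atoms: acetic anhydride, CC(=O)OC(C)=O
Why: O-acetylation of the phenol (nucleophilic acyl substitution) masks the acidic ortho-hydroxyl during the cross-coupling, and the aryl acetate is a protecting group that step 3 removes at no extra cost.

Step 2
Reactants: 2 methyl 4-acetoxy-3-bromobenzoate; 3 (R)-2-(2,2-dimethyl-5-oxo-1,3-dioxolan-4-yl)acetic acid
Product: 4 methyl 4-acetoxy-3-{[(4R)-2,2-dimethyl-5-oxo-1,3-dioxolan-4-yl]methyl}benzoate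
Conditions: 3 (1.5 equiv) as its Cs salt (Cs2CO3, 0.75 equiv), Ir[dF(CF3)ppy]2(dtbbpy)PF6 (1 mol %), NiCl2·glyme (10 mol %), dtbbpy (15 mol %), DMF, 450 nm LEDs, rt
Reagents that add atoms: none
Why: Metallaphotoredox decarboxylative C(sp3)–C(sp2) cross-coupling, in which excited Ir[dF(CF3)ppy]2(dtbbpy)PF6 oxidises the carboxylate, loss of CO2 gives a primary radical that is captured by ArNi(dtbbpy)Br formed from 2, and reductive elimination makes the C-4 to C-4a bond; the (R) centre bought with 3 sits beta to the radical, is not touched and keeps its configuration.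

Step 3
Reactants: 4 methyl 4-acetoxy-3-{[(4R)-2,2-dimethyl-5-oxo-1,3-dioxolan-4-yl]methyl}benzoate
Product: 5 methyl 4-hydroxy-3-{(2R)-2-hydroxy-3-[methoxy(methyl)amino]-3-oxopropyl}benzoate
Conditions: MeNH(OMe)·HCl (2.4 equiv), AlMe3 (2.4 equiv), CH2Cl2, −10 to 0 °C; then 1 M HCl
Reagents that add atoms: N,O-dimethylhydroxylamine hydrochloride, CNOC.Cl
Why: Weinreb aminolysis, in which Me(Cl)Al–N(OMe)Me opens the activated dioxolanone at its acyl carbon (acetone is lost on work-up) and a second equivalent cleaves the aryl acetate; the C–O bond at the stereocentre is not broken, so (R) is retained, and the methyl benzoate, deactivated by the para phenoxide, should be left alone at 0 °C.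

Step 4
Reactants: 5 methyl 4-hydroxy-3-{(2R)-2-hydroxy-3-[methoxy(methyl)amino]-3-oxopropyl}benzoate; 6 5-bromo-2-methylpent-2-ene
Product: 8 methyl 4-hydroxy-3-[(2R)-2-hydroxy-7-methyl-3-oxooct-6-en-1-yl]benzoate, via (4-methylpent-3-en-1-yl)magnesium bromide 7 (not isolated)
Conditions: 6, Mg, THF, rt; then 5, THF, −40 to 0 °C (3.5 equiv of 7); aq. NH4Cl
Reagents that add atoms: none
Why: Weinreb ketone synthesis, in which two equivalents of 7 deprotonate the phenol and the alcohol and a third adds to the amide to give a chelated tetrahedral intermediate that collapses to the ketone only on work-up, so there is no over-addition and the alpha-hydroxy stereocentre is not exposed to base as a ketone.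

Step 5
Reactants: 8 methyl 4-hydroxy-3-[(2R)-2-hydroxy-7-methyl-3-oxooct-6-en-1-yl]benzoate
Product: 9 methyl 3-[(2R,3S)-2,3-dihydroxy-3,7-dimethyloct-6-en-1-yl]-4-hydroxybenzoate
Conditions: MeMgBr (4 equiv), THF/Et2O, −78 to −40 °C; aq. NH4Cl
Reagents that add atoms: methylmagnesium bromide, C[Mg]Br
Why: Cram-chelate (chelation-controlled) Grignard addition, in which the magnesium alkoxide of the alpha-hydroxyl and the ketone oxygen form a five-membered chelate and methyl attacks the carbonyl face on the side of H, opposite the ArCH2 group, which sets the tertiary carbinol as (3S) under control of the bought (2R) centre (expected dr about 10:1 or better).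

Step 6
Reactants: 9 methyl 3-[(2R,3S)-2,3-dihydroxy-3,7-dimethyloct-6-en-1-yl]-4-hydroxybenzoate
Product: 12 methyl (2R,3R)-3-acetoxy-2-methyl-2-(4-methylpent-3-en-1-yl)chromane-6-carboxylate, via cyclic orthoacetate 10 (not isolated), via dioxolan-2-ylium ion 11 (not isolated)
Conditions: MeC(OMe)3 (1.3 equiv), PPTS (5 mol %), CH2Cl2, rt, then evaporate; BF3·OEt2 (20 mol %), CH2Cl2, −78 to 0 °C
Reagents that add atoms: trimethyl orthoacetate, CC(OC)(OC)OC
Why: Proposed new method: a phenol-terminated acetoxonium cycloetherification, in which the diol condenses with the orthoester to 10, BF3·OEt2 removes methoxide to give the bridged cation 11 whose tertiary C–O bond carries most of the positive charge, and the phenol attacks that carbon from the back in a 6-endo ring closure (inversion at C-2, from S to R) while the secondary C–O bond stays intact and emerges as the C-3 acetate with retention, so the ring, the second stereocentre and the acetate are delivered in one operation; the closest known reaction types are the orthoester-mediated acetoxonium cyclisation of 1,2,n-triols by aliphatic hydroxyl groups in the exo mode, the Kolb–Sharpless halide opening of the same cations, and the acid-promoted 6-endo opening of trisubstituted epoxides by phenols, but a phenol opening the tertiary carbon of an acetoxonium ion in the endo mode has not, to my knowledge, been shown.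

Step 7
Reactants: 12 methyl (2R,3R)-3-acetoxy-2-methyl-2-(4-methylpent-3-en-1-yl)chromane-6-carboxylate
Product: 13 methyl (2R,3R)-3-acetoxy-2-[(2E)-4-hydroxy-4-methylpent-2-en-1-yl]-2-methylchromane-6-carboxylate
Conditions: (PhSe)2 (10 mol %), Et4NBr (20 mol %), MgSO4, MeCN/H2O (5:1), Pt anode, Pt cathode, undivided cell, 5 mA cm−2, about 3 F mol−1, rt
Reagents that add atoms: water, O
Why: Electrochemical oxyselenenylation–deselenenylation (allylic hydroxylation with transposition), in which anodically generated PhSeBr/PhSeOH adds across the trisubstituted alkene with water at the tertiary carbon (Markovnikov), the selenide is oxidised at the anode to the selenoxide, and syn-elimination can only take a hydrogen from the chain CH2 next to C-2 (the carbinol carbon has none), giving the (E)-allylic tertiary alcohol regiospecifically without touching either stereocentre.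

## Compound list

1 | methyl 3-bromo-4-hydroxybenzoate | COC(=O)c1ccc(O)c(Br)c1 | starting material
2 | methyl 4-acetoxy-3-bromobenzoate | COC(=O)c1ccc(OC(C)=O)c(Br)c1 | intermediate
3 | (R)-2-(2,2-dimethyl-5-oxo-1,3-dioxolan-4-yl)acetic acid | OC(=O)C[C@H]1OC(C)(C)OC1=O | starting material
4 | methyl 4-acetoxy-3-{[(4R)-2,2-dimethyl-5-oxo-1,3-dioxolan-4-yl]methyl}benzoate | COC(=O)c1ccc(OC(C)=O)c(c1)C[C@H]1OC(C)(C)OC1=O | intermediate
5 | methyl 4-hydroxy-3-{(2R)-2-hydroxy-3-[methoxy(methyl)amino]-3-oxopropyl}benzoate | COC(=O)c1ccc(O)c(c1)C[C@@H](O)C(=O)N(C)OC | intermediate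
6 | 5-bromo-2-methylpent-2-ene | CC(C)=CCCBr | starting material
7 | (4-methylpent-3-en-1-yl)magnesium bromide | CC(C)=CCC[Mg]Br | intermediate
8 | methyl 4-hydroxy-3-[(2R)-2-hydroxy-7-methyl-3-oxooct-6-en-1-yl]benzoate | COC(=O)c1ccc(O)c(c1)C[C@@H](O)C(=O)CCC=C(C)C | intermediate
9 | methyl 3-[(2R,3S)-2,3-dihydroxy-3,7-dimethyloct-6-en-1-yl]-4-hydroxybenzoate | COC(=O)c1ccc(O)c(c1)C[C@@H](O)[C@@](C)(O)CCC=C(C)C | intermediate
10 | cyclic orthoacetate methyl 4-hydroxy-3-{[(4R,5S)-2-methoxy-2,5-dimethyl-5-(4-methylpent-3-en-1-yl)-1,3-dioxolan-4-yl]methyl}benzoate (both epimers at the orthoester carbon) | COC(=O)c1ccc(O)c(c1)C[C@H]1OC(C)(OC)O[C@@]1(C)CCC=C(C)C | intermediate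
11 | dioxolan-2-ylium ion (4R,5S)-4-[2-hydroxy-5-(methoxycarbonyl)benzyl]-2,5-dimethyl-5-(4-methylpent-3-en-1-yl)-1,3-dioxolan-2-ylium methoxytrifluoroborate | COC(=O)c1ccc(O)c(c1)C[C@H]1OC(C)=[O+][C@@]1(C)CCC=C(C)C.CO[B-](F)(F)F | intermediate
12 | methyl (2R,3R)-3-acetoxy-2-methyl-2-(4-methylpent-3-en-1-yl)chromane-6-carboxylate | COC(=O)c1ccc2c(c1)C[C@@H](OC(C)=O)[C@@](C)(CCC=C(C)C)O2 | intermediate
13 | methyl (2R,3R)-3-acetoxy-2-[(2E)-4-hydroxy-4-methylpent-2-en-1-yl]-2-methylchromane-6-carboxylate | COC(=O)c1ccc2c(c1)C[C@@H](OC(C)=O)[C@@](C)(C/C=C/C(C)(C)O)O2 | target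

## Step count and risks

Total step count: 7. Longest linear sequence: 7 steps (1 to 13); 3 and 6 enter as bought building blocks.

Stereochemistry check: C-3 (R) comes unchanged from 3 through 4, 5, 8, 9 and 12. C-2 is made (S) in step 5 and inverted to (R) in step 6. Step 7 touches neither centre.

The three steps most likely to fail:

The new ring closure (step 6) is the largest risk. The phenol could attack the secondary carbon of 11 instead (5-exo, giving a dihydrobenzofuran), or the tertiary carbon could ionise fully and lose its configuration. The fallback uses known chemistry only, sets out from 9 and comes back at 12. Diol 9 is converted into the epoxide with overall retention by the Kolb–Sharpless sequence: the same cyclic orthoacetate 10 is opened with Me3SiCl to the chloro acetate methyl 3-[(2R,3R)-2-acetoxy-3-chloro-3,7-dimethyloct-6-en-1-yl]-4-hydroxybenzoate F2 (the regiochemistry of chloride opening does not matter for the epoxide), and K2CO3 in MeOH closes it to the epoxide methyl 4-hydroxy-3-{[(2R,3S)-3-methyl-3-(4-methylpent-3-en-1-yl)oxiran-2-yl]methyl}benzoate F3. Camphorsulfonic acid in CH2Cl2 at −20 °C then brings about the familiar 6-endo opening of the trisubstituted epoxide by the phenol at the tertiary carbon with inversion, giving the chromanol methyl (2R,3R)-3-hydroxy-2-methyl-2-(4-methylpent-3-en-1-yl)chromane-6-carboxylate F4. Ac2O, pyridine and DMAP give 12.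

The photochemical coupling (step 2) comes next. The unstabilised primary radical may be captured poorly by the nickel complex, and the dioxolanone or the aryl acetate may not survive the carboxylate medium. The fallback sets out from 3 and comes back at 4. Acid 3 is converted with N-hydroxyphthalimide and N,N′-diisopropylcarbodiimide into the redox-active ester 1,3-dioxoisoindolin-2-yl 2-[(4R)-2,2-dimethyl-5-oxo-1,3-dioxolan-4-yl]acetate F1, which is joined to 2 in a thermal reductive cross-electrophile coupling (NiBr2·glyme, dtbbpy, Zn, DMA, rt) to give 4.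

The electrolysis (step 7) is third. Bromide-mediated anodic chemistry could brominate the alkene or the arene, or the product could be oxidised further. The fallback sets out from 12 and comes back at 13. A photochemical singlet-oxygen ene reaction (O2, tetraphenylporphyrin, visible light, CH2Cl2, 0 °C) gives the allylic hydroperoxide methyl (2R,3R)-3-acetoxy-2-[(2E)-4-hydroperoxy-4-methylpent-2-en-1-yl]-2-methylchromane-6-carboxylate F5, and PPh3 reduces it to 13. This ene reaction is only about 1:1 regioselective on a prenyl-type terminus, so roughly half the material is lost, which is why it is the fallback and not the main step.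

Further compounds
F1 | step 2 | 1,3-dioxoisoindolin-2-yl 2-[(4R)-2,2-dimethyl-5-oxo-1,3-dioxolan-4-yl]acetate | O=C(C[C@H]1OC(C)(C)OC1=O)ON1C(=O)c2ccccc2C1=O
F2 | step 6 | methyl 3-[(2R,3R)-2-acetoxy-3-chloro-3,7-dimethyloct-6-en-1-yl]-4-hydroxybenzoate | COC(=O)c1ccc(O)c(c1)C[C@@H](OC(C)=O)[C@](C)(Cl)CCC=C(C)C
F3 | step 6 | methyl 4-hydroxy-3-{[(2R,3S)-3-methyl-3-(4-methylpent-3-en-1-yl)oxiran-2-yl]methyl}benzoate | COC(=O)c1ccc(O)c(c1)C[C@H]1O[C@@]1(C)CCC=C(C)C
F4 | step 6 | methyl (2R,3R)-3-hydroxy-2-methyl-2-(4-methylpent-3-en-1-yl)chromane-6-carboxylate | COC(=O)c1ccc2c(c1)C[C@@H](O)[C@@](C)(CCC=C(C)C)O2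
F5 | step 7 | methyl (2R,3R)-3-acetoxy-2-[(2E)-4-hydroperoxy-4-methylpent-2-en-1-yl]-2-methylchromane-6-carboxylate | COC(=O)c1ccc2c(c1)C[C@@H](OC(C)=O)[C@@](C)(C/C=C/C(C)(C)OO)O2
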